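A molar of extra solid substrate costs days, and I wanted that price in days per molar, since the flask holds more solid than either run.

| flask | solid substrate | reagent | free catalyst | remark | time |
|---|---|---|---|---|---|
| epsilon | 1 M | 2.4 M | 300 mM | run made earlier |  |
| alpha | 1.5 M | 2.4 M | 300 mM | run made earlier |  |
| flask | 2.0 M | 2.40 M | 300 mM |  | 15 d |

- epsilon (time / d: target / %, isomer of the product / %): 1.25: 58, 18; 2.50: 47, 35; 4.00: 45, 46; 5.00: 41, 48; 6.00: 37, 52; 8.00: 33, 56; 10.0: 34, 59
- alpha (time / d: target / %, isomer of the product / %): 0.500: 15, 2; 1.25: 39, 13; 2.50: 51, 29; 4.00: 45, 40; 5.00: 40, 40; 8.00: 37, 51; 10.0: 36, 54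

(readings scatter by 1.5 percentage points)

- solid substrate is a solid; its amount is given per volume of the solution
- the analysis behind the earlier runs scatters by 1.5 percentage points, standard deviation
- at the start none of the solid substrate is in solution

* share of target in target plus isomer of the product at 2.5 h
* share of target in target plus isomer of the product at 15 d
* which of target and isomer of the product there is more of at 15 d

I took the even case, as much target as isomer of the product, as the zero of my scale, and called its time t_L. The epsilon run read nearly level at 4.00 d, with 45% against 46%, and the alpha run read level at 5.00 d, with 40% against 40%, each reading scattering by 1.5 percentage points. I took these two readings as rough crossing times, and they gave my first price: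

1.00 d for 0.500 M more charge, so t_L = 6.00 d

The second price came from other readings. By 1.25 d, target plus isomer had grown at a feed f of 0.624 M d⁻¹ in the alpha run and 0.608 M d⁻¹ in the epsilon run, nearly the same molar gain from different charges. Each extra molar should then take 1/f:

0.801 d for the 0.500 M beyond the alpha run, so t_L = 5.80 d

Both ways start from the same alpha reading, so only the prices are a check. They part by 0.200 d, less than the spacing of the readings. I carried this level time, the alpha reading of level plus the extra charge over f. Since 15 d lies 9.20 d past it, I expected the isomer ahead, but I committed to no share.

The forecast gave 96%, 38% and isomer of the product in the lead, holding that “it finishes dissolving later”.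

The flask gave 94.5% and 36.7%, with isomer of the product ahead at 52.1% against 30.2% of target.

    starting material + reagent ⇌ target (K = 2.22 M⁻¹, k = 0.102 M⁻¹ h⁻¹)
    starting material + reagent ⇌ isomer of the product (K = 24.0 M⁻¹, k = 0.00370 M⁻¹ h⁻¹)
    target + free catalyst ⇌ isomer of the product + free catalyst, rate k3*[free catalyst]*[target] forward; the back reaction follows from the equilibrium constant (k = 0.0785 M⁻¹ h⁻¹)
    solid substrate ⇌ starting material, rate k4*(cs4 - [starting material]) while solid is left; crystals form when [starting material] > cs4 (solubility = 1.10 M, k = 0.0403 h⁻¹)
    free catalyst → spent catalyst (k = 0.0207 h⁻¹)

The flask drew level at 5.86 d, against my 5.80 d. The neighbouring flask, charged with 0.50 M of solid substrate and otherwise the same, gets from the same line t_L = 3.40 d. Its end therefore lies 11.6 d past level, later on the scale than the flask's 9.20 d. At 15 d the neighbour's share of target stood at 28.1%, below the flask's 36.7%, with isomer of the product at 67.5% of its charge.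

(The readings were computed for an exercise.)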